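Atom numbers C1–C15 follow the germacrane numbering of the target (C1 ketone, C2=C3 enol ether, C4=C5, C6 lactone carbinol, C7, C8 ester carbinol, C9, C10 quaternary, C11=C13 exo-methylene, C12 lactone carbonyl, C14 methyl, C15 hydroxymethyl). The target is (4Z,6S,7S,8R,10R).

## Structural features

The target is a ten-membered carbocycle (C1–C10) bridged by an ether oxygen between C3 and C10, which creates a 3(2H)-furanone (O–C3=C2–C1(=O)–C10) and a nine-membered oxacycle (O, C3–C10), i.e. an 11-oxabicyclo[6.2.1]undecadienone. A trans-fused α-methylene-γ-butyrolactone (C6–O–C12(=O)–C11(=C13)–C7) sits on C6/C7; C8 carries an (E)-crotonate, C4 a hydroxymethyl group and C10 a methyl group. C6, C7 and C8 are contiguous and form an all-syn O/C/O triad along C5–C9, while the quaternary C10 is 1,3 to C8 and insulated from it by C9H2. The C4=C5 olefin is Z (cis in the ring) and cross-conjugated with the furanone, and the lactone oxygen on C6 is allylic, so the dienone/allylic ester array, the exo-methylene lactone and the crotonate are all sensitive to bases and nucleophiles. The real difficulty is the strained bridged medium ring with a bridgehead enol ether and a Z-trisubstituted olefin, which resists end-to-end closure. The key step exploits two facts: the furanone is the cyclodehydrated form of a 10-hydroxy-1,3-dione (C10–OH, C1=O, C3=O), and the acyl carbon C3 lies five ring atoms from the C8 oxygen (C3–C4=C5–C6–C7–C8). C3 can therefore be parked on O8 as a seven-membered Z-enoate lactone and handed over to C2 with ring expansion, which releases O8 as exactly the hydroxyl that the crotonate needs.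

## Logic of the disconnections

28 back to 24: the C15 O–Si bond, the C11=C13 π bond (retro-addition of dimethylamine gives 25) and the C8 O–acyl bond are cut. The exo-methylene lactone and the crotonate are Michael acceptors that would not survive enolate chemistry, so they are unveiled last. The gain is that 24 tolerates strong base and acid. The demand is three mild, chemoselective closing steps.

24 back to 21 (key disconnection): the C2–C3 bond and the O10–C3 bond are cut and C3 is reconnected to O8. In one sentence, 21, a seven-membered enoate lactone with a 2-hydroxy-3-oxobutyl arm, is ring-expanded by O→C acyl transfer to a ten-membered β-diketone that dehydrates to 24. The ten-membered carbocycle, the furanone and the ether bridge collapse to a fused 7/5 bis-lactone with an open arm, and the Z olefin is stored in a small ring. The forward step needs the C2 enolate to attack C3 selectively and the dehydration to run through O10.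

21 back to 13 and 17: the C4=C5 double bond (olefination) and the O8–C3 ester bond are cut; the C5 aldehyde and C1 ketone of 20 are traced through 19 to the silyl ethers of 18. This separates the three-carbon unit C3/C4/C15 (17) from a monocyclic lactone diol (13). The forward steps need esterification of the secondary C8–OH in the presence of the tertiary C10–OH, removal of two silyl groups while a third stays, and a seven-membered ring closure.

13 back to 12 and 11: the C8–H bond is cut (carbinol to ketone) and the ketone is masked as the dithiane of 11. This removes the C8 stereocentre and turns C8 into an acyl-anion carbon. The forward reduction must deliver the 8R carbinol, 1,3-anti to the C10 hydroxyl.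

11 back to 6 and 8: the C7–C8 bond and the C11–C13 bond are cut. Three components (6, 8 and an iminium salt) are joined in one flask, C7 is set trans to C6 by the five-membered ring, and C13 enters as a masked methylene. The demand is 1,4-addition of a hindered dithiane anion and enolate trapping.

6 back to 4, 3, 2 and 1: the C8–C9 bond is cut (dithiane anion plus epoxide), then the silyl ether, then the epoxide C–O bonds. The C10 stereocentre is reduced to a reagent-controlled epoxidation of racemic 1. The forward steps need opening at the CH2 terminus of the epoxide and an efficient kinetic resolution.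

17 back to 16, 14 and 15, and 8 back to 7: the C4–C15 bond is cut (alkylation of 14 by 15) and the benzyl ester is removed; 8 is the silyl ether of chiral-pool 7, which supplies C5, C6, C7, C11 and C12 with C6 already configured.

## Other disconnections considered

Alternative 1: (the first that comes to mind) cut C6–C7 and the lactone C12–O bond. The forward key step is an intramolecular Barbier-type allylation (Zn, In or CrCl2) of the C6 enal by the 2-(bromomethyl)acrylate unit in seco compound A1, followed by lactonisation. This is a genuine end-to-end closure of the strained bicycle, and its transition state must also deliver C6 and C7 in the trans sense against the resident C8 centre. A1 also carries a Z, furanone-conjugated enal next to an allylic bromide. The chosen route sets C6/C7 on a five-membered ring with ring-enforced trans control and pays only for a seven-membered transition state when the large ring appears.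

Alternative 2: cut C9–C10 and the O–C7 bond of a vinyl-dihydropyran. The forward key step is a Cu- or Rh-carbenoid from diazo ketone A2, oxonium ylide formation and [2,3]-sigmatropic ring expansion to the 11-oxabicyclo[6.2.1] skeleton. The ring system maps perfectly, but the rearrangement by its mechanism places the new olefin at C7=C8 and leaves a saturated tetrahydrofuran-3-one. The carbon branch at C7, the oxygen at C8 and the C2=C3 unsaturation would all have to be installed on a medium-ring olefin afterwards, and the methyl-substituted diazo ketone is prone to 1,2-hydride shift. The chosen plan is shorter after the key step.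

Alternative 3: cut the C3=C8 enol-ether double bond of the tricyclic dienol ether A3. The forward key step is oxidative cleavage to a nine-membered keto lactone (O10–C3 ester), followed by a five-membered O→C acyl shift to the furanone. The cleavage must distinguish the enol-ether bond from the conjugated C4=C5 bond of the same diene. C8 would emerge as a ketone that has to be reduced inside a flexible nine-membered ring and next to the C1 acetyl, and C10 on the dihydrofuran is too remote from C6/C7 for ring control. In the chosen plan C8 is set by a hydroxyl-directed reduction on an open chain and its oxygen doubles as the leaving group of the key step.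

Key step: step 14

Remark: (5R)-5-(hydroxymethyl)furan-2(5H)-one (7) is taken as a catalogue chiral-pool butenolide; all other starting materials and reagents are standard catalogue compounds.

## Steps

Step 1
Reactants: 1 (±)-3-methylbut-3-en-2-ol
Product: 2 (1S)-1-[(2R)-2-methyloxiran-2-yl]ethan-1-ol
Conditions: Ti(OiPr)4 (cat.), L-(+)-DIPT (cat.), t-BuOOH (0.6 equiv), 4 Å MS, CH2Cl2, −20 °C
Reagents that add atoms: tert-butyl hydroperoxide, CC(C)(C)OO
Why: Sharpless kinetic resolution (Katsuki–Sharpless epoxidation): with L-(+)-tartrate the (S)-alcohol is epoxidised fast on the face that gives the (R)-configured quaternary epoxide carbon (future C10) as the erythro epoxy alcohol, and the (R)-alcohol is left behind.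

Step 2
Reactants: 2 (1S)-1-[(2R)-2-methyloxiran-2-yl]ethan-1-ol
Product: 3 triethyl{(1S)-1-[(2R)-2-methyloxiran-2-yl]ethoxy}silane
Conditions: TESCl, imidazole, CH2Cl2, 0 °C
Reagents that add atoms: chlorotriethylsilane, CC[Si](Cl)(CC)CC
Why: Standard silylation of a secondary alcohol; TES is chosen so that it can later be removed together with a primary TBS ether while a primary TIPS ether stays.

Step 3
Reactants: 4 1,3-dithiane; 3 triethyl{(1S)-1-[(2R)-2-methyloxiran-2-yl]ethoxy}silane
Product: 6 (2R,3S)-1-(1,3-dithian-2-yl)-2-methyl-3-[(triethylsilyl)oxy]butan-2-ol, via 2-lithio-1,3-dithiane 5 (not isolated)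
Conditions: n-BuLi, THF, −30 °C; then 3, −30 → 0 °C; H2O
Reagents that add atoms: none
Why: Corey–Seebach alkylation: the lithiated dithiane opens the 2,2-disubstituted epoxide by SN2 at its CH2 terminus, forming C8–C9 and leaving the tertiary C10 centre untouched.

Step 4
Reactants: 7 (5R)-5-(hydroxymethyl)furan-2(5H)-one
Product: 8 (5R)-5-{[(tert-butyldimethylsilyl)oxy]methyl}furan-2(5H)-one
Conditions: TBSCl, imidazole, CH2Cl2, 0 °C → rt
Reagents that add atoms: tert-butylchlorodimethylsilane, CC(C)(C)[Si](C)(C)Cl
Why: Standard silylation of a primary alcohol under non-basic conditions that do not racemise or open the butenolide.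

Step 5
Reactants: 6 (2R,3S)-1-(1,3-dithian-2-yl)-2-methyl-3-[(triethylsilyl)oxy]butan-2-ol; 8 (5R)-5-{[(tert-butyldimethylsilyl)oxy]methyl}furan-2(5H)-one
Product: 11 (3S,4R,5R)-5-{[(tert-butyldimethylsilyl)oxy]methyl}-3-[(dimethylamino)methyl]-4-{2-[(2R,3S)-2-hydroxy-2-methyl-3-(triethylsilyloxy)butyl]-1,3-dithian-2-yl}oxolan-2-one, via dilithiated dithiane alkoxide 9 (not isolated), via lithium lactone enolate 10 (not isolated)
Conditions: t-BuLi (2.2 equiv), THF–HMPA (9:1), −78 °C; then 8, −78 °C; then Me2N=CH2+ I−, −78 → 0 °C; H2O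
Reagents that add atoms: N,N-dimethylmethyleneiminium iodide (Eschenmoser's salt), C=[N+](C)C.[I-]
Why: Corey–Seebach dithiane anion conjugate addition to a γ-substituted butenolide (1,4 in THF–HMPA) occurs anti to the C6 CH2OTBS group and sets C7 trans to C6. The lactone enolate is then trapped anti to the new C7 substituent in a Mannich reaction, which installs C13 as a base-stable masked exo-methylene.

Step 6
Reactants: 11 (3S,4R,5R)-5-{[(tert-butyldimethylsilyl)oxy]methyl}-3-[(dimethylamino)methyl]-4-{2-[(2R,3S)-2-hydroxy-2-methyl-3-(triethylsilyloxy)butyl]-1,3-dithian-2-yl}oxolan-2-one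
Product: 12 (3S,4R,5R)-5-{[(tert-butyldimethylsilyl)oxy]methyl}-3-[(dimethylamino)methyl]-4-[(3R,4S)-3-hydroxy-3-methyl-4-(triethylsilyloxy)pentanoyl]oxolan-2-one
Conditions: Hg(ClO4)2, CaCO3, THF–H2O (5:1), 0 °C
Reagents that add atoms: water, O
Why: Mercury(II)-assisted dithiane hydrolysis under carbonate buffering tolerates the amine and the silyl ethers; the all-trans lactone is the thermodynamic isomer, so C7 next to the new ketone has nothing to epimerise to.

Step 7
Reactants: 12 (3S,4R,5R)-5-{[(tert-butyldimethylsilyl)oxy]methyl}-3-[(dimethylamino)methyl]-4-[(3R,4S)-3-hydroxy-3-methyl-4-(triethylsilyloxy)pentanoyl]oxolan-2-one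
Product: 13 (3S,4S,5R)-5-{[(tert-butyldimethylsilyl)oxy]methyl}-3-[(dimethylamino)methyl]-4-[(1R,3R,4S)-1,3-dihydroxy-3-methyl-4-(triethylsilyloxy)pentyl]oxolan-2-one
Conditions: Me4NBH(OAc)3, MeCN–AcOH (1:1), −30 °C
Reagents that add atoms: none
Why: Evans–Saksena hydroxyl-directed reduction: the free tertiary C10–OH binds boron and hydride is delivered intramolecularly through a chair with the larger C1 branch of C10 equatorial. This gives the 1,3-anti C8/C10 diol (8R) and overrides the Felkin preference of the C7 centre.

Step 8
Reactants: 14 benzyl (diethoxyphosphoryl)acetate; 15 (chloromethoxy)tri(propan-2-yl)silane (TOM-Cl)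
Product: 16 benzyl 2-(diethoxyphosphoryl)-3-[(triisopropylsilyl)oxy]propanoate (racemic)
Conditions: NaH, THF, 0 °C; then 15, 0 °C → rt
Reagents that add atoms: none
Why: C-alkylation of a phosphonoacetate enolate by an α-chloro ether (as with MOMCl or BOMCl) brings in C15 already as its TIPS ether; one equivalent of base limits dialkylation.

Step 9
Reactants: 16 benzyl 2-(diethoxyphosphoryl)-3-[(triisopropylsilyl)oxy]propanoate
Product: 17 2-(diethoxyphosphoryl)-3-[(triisopropylsilyl)oxy]propanoic acid (racemic)
Conditions: H2 (1 atm), Pd/C, EtOAc, rt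
Reagents that add atoms: none
Why: Neutral hydrogenolysis of the benzyl ester frees the acid without exposing the β-silyloxy phosphonate to base, which could cause β-elimination.

Step 10
Reactants: 13 (3S,4S,5R)-5-{[(tert-butyldimethylsilyl)oxy]methyl}-3-[(dimethylamino)methyl]-4-[(1R,3R,4S)-1,3-dihydroxy-3-methyl-4-(triethylsilyloxy)pentyl]oxolan-2-one; 17 2-(diethoxyphosphoryl)-3-[(triisopropylsilyl)oxy]propanoic acid
Product: 18 (1R,3R,4S)-1-[(2R,3S,4S)-2-{[(tert-butyldimethylsilyl)oxy]methyl}-4-[(dimethylamino)methyl]-5-oxooxolan-3-yl]-3-hydroxy-3-methyl-4-[(triethylsilyl)oxy]pentyl 2-(diethoxyphosphoryl)-3-[(triisopropylsilyl)oxy]propanoate (both epimers at the phosphonate carbon)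
Conditions: DCC, DMAP (cat.), CH2Cl2, 0 °C → rt
Reagents that add atoms: none
Why: Steglich esterification acylates the secondary C8–OH and leaves the tertiary C10–OH alone; the phosphonate carbon becomes sp2 later, so its configuration does not matter.

Step 11
Reactants: 18 (C8 phosphonoacetate, as named in step 10)
Product: 19 (1R,3R,4S)-1-[(2R,3S,4S)-4-[(dimethylamino)methyl]-2-(hydroxymethyl)-5-oxooxolan-3-yl]-3,4-dihydroxy-3-methylpentyl 2-(diethoxyphosphoryl)-3-[(triisopropylsilyl)oxy]propanoate
Conditions: HF·pyridine, pyridine, THF, 0 °C → rt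
Reagents that add atoms: none
Why: Fluoride/acid desilylation removes the primary TBS and the secondary TES ether much faster than the primary TIPS ether, which should stay on C15.

Step 12
Reactants: 19 (triol, as named in step 11)
Product: 20 (1R,3R)-1-[(2R,3S,4S)-4-[(dimethylamino)methyl]-2-formyl-5-oxooxolan-3-yl]-3-hydroxy-3-methyl-4-oxopentyl 2-(diethoxyphosphoryl)-3-[(triisopropylsilyl)oxy]propanoate
Conditions: Dess–Martin periodinane (2.5 equiv), CH2Cl2, 0 °C → rt
Reagents that add atoms: none
Why: Dess–Martin oxidation takes the primary C5 alcohol to the aldehyde and the secondary C1 alcohol to the methyl ketone in one operation; the tertiary C10–OH cannot be oxidised and the 1,2-diol is not cleaved.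

Step 13
Reactants: 20 (keto aldehyde, as named in step 12)
Product: 21 (3S,3aS,4R,8aS)-3-[(dimethylamino)methyl]-4-[(2R)-2-hydroxy-2-methyl-3-oxobutyl]-7-{[(triisopropylsilyl)oxy]methyl}-3,3a,4,8a-tetrahydro-2H-furo[3,2-c]oxepine-2,6-dione (γ-lactone trans-fused to a seven-membered enoate lactone)
Conditions: LiCl, i-Pr2NEt, MeCN (2 mM), rt
Reagents that add atoms: none
Why: Intramolecular Horner–Wadsworth–Emmons olefination under Masamune–Roush conditions closes the seven-membered lactone, and the ring forces C4=C5 to be cis, which is the Z geometry of the target. The aldehyde should react ahead of the hindered ketone, and the mild base spares the epimerisable C6.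

Step 14
Reactants: 21 (bis-lactone, as named in step 13)
Product: 24 (4Z,6S,7S,8R,10R,11S)-8-hydroxy furanone: the target skeleton with free C8–OH, C15–OTIPS and an (S)-C11–CH2NMe2 group in place of the exo-methylene, via ring-expanded hydroxy β-diketone 22 (not isolated), via bridged hemiketal 23 (not isolated)
Conditions: LiHMDS (2.1 equiv), THF (5 mM), −78 → −40 °C; then cannulation into 1 M HCl–THF, 0 °C → rt
Reagents that add atoms: none
Why: Proposed new method: ring-expanding O→C acyl transfer: LiHMDS deprotonates the C10 hydroxyl and the methyl ketone (C2), the C2 enolate adds to the lactone carbonyl C3 through a seven-membered cyclic transition state (C2–C1–C10–C9–C8–O8–C3), and the tetrahedral adduct expels the C8 alkoxide, which opens the seven-membered lactone into the ten-membered carbocycle 22 (ring expansion by three atoms, no end-to-end macrocyclisation); proton transfer from the doubly activated C2–H2 to that alkoxide locks 22 as its lithium β-diketonate. The closest known reaction type is the base-induced O→C acyl shift (intramolecular Claisen, Baker–Venkataraman type) of α-acyloxy ketones that leads to 3(2H)-furanones, together with Dieckmann-type attack of enolates on lactone carbonyls; what is new is its use to expand a lactone into a medium carbocycle. On inverse quench into acid the C10 hydroxyl adds to C3 (5-exo-trig, hemiketal 23) and dehydration toward C2 closes the furanone ring, which creates the bridged nine-membered oxacycle at the same time. No stereocentre is formed: C6, C7, C8, C10 and C11 are spectators and the Z geometry of C4=C5 is inherited from the seven-membered ring. The step needs enolisation at the methyl ketone and not at the hindered tertiary C11–H of the γ-lactone (pKa gap, kinetic base at −78 °C), attack at C3 and not at C12 (eight-membered transition state), and dehydration through O10 and not O8 (O8 can only form a lactol at C1 or a seven-membered hemiketal at C3, both reversible in aqueous acid, whereas the cross-conjugated 3(2H)-furanone is the acid-stable sink). The driving forces are diketonate formation under base, release of the trans-fused 5/7 bis-lactone, and the irreversible dehydration.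

Step 15
Reactants: 24 (8-hydroxy furanone, as named in step 14)
Product: 25 8-O-[(E)-but-2-enoyl] derivative of 24 (4Z,6S,7S,8R,10R,11S)
Conditions: (E)-crotonic anhydride, DMAP, pyridine, CH2Cl2, 0 °C → rt
Reagents that add atoms: (E)-but-2-enoic anhydride, C/C=C/C(=O)OC(=O)/C=C/C
Why: DMAP-catalysed acylation of the only free hydroxyl; the anhydride avoids the ketene pathway of crotonyl chloride that would deconjugate the ester.

Step 16
Reactants: 25 (crotonate, as named in step 15)
Product: 27 15-O-triisopropylsilyl ether of the target (4Z,6S,7S,8R,10R), via trimethylammonium iodide 26 (not isolated)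
Conditions: MeI, MeCN, rt; then aq. NaHCO3, rt
Reagents that add atoms: none
Why: N-Methylation of the tertiary amine followed by E1cB (Hofmann-type) loss of trimethylamine from the β-ammonio lactone regenerates the exo-methylene under conditions that the furanone and the crotonate tolerate.

Step 17
Reactants: 27 (15-O-TIPS ether of the target)
Product: 28 CNP0225232.1 (target), (4Z,6S,7S,8R,10R)
Conditions: HF·pyridine, pyridine, THF, 0 °C → rt
Reagents that add atoms: none
Why: Buffered fluoride desilylation of the primary allylic TIPS ether is non-basic and non-nucleophilic enough for the exo-methylene lactone, the crotonate and the dienone.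

## Compound list

1 | (±)-3-methylbut-3-en-2-ol | CC(O)C(C)=C | starting material
2 | (1S)-1-[(2R)-2-methyloxiran-2-yl]ethan-1-ol | C[C@H](O)[C@@]1(C)CO1 | intermediate
3 | triethyl{(1S)-1-[(2R)-2-methyloxiran-2-yl]ethoxy}silane | C[C@H](O[Si](CC)(CC)CC)[C@@]1(C)CO1 | intermediate
4 | 1,3-dithiane | C1CSCSC1 | starting material
5 | 2-lithio-1,3-dithiane | [Li]C1SCCCS1 | intermediate
6 | (2R,3S)-1-(1,3-dithian-2-yl)-2-methyl-3-[(triethylsilyl)oxy]butan-2-ol | C[C@H](O[Si](CC)(CC)CC)[C@@](C)(CC1SCCCS1)O | intermediate
7 | (5R)-5-(hydroxymethyl)furan-2(5H)-one | O=C1O[C@H](C=C1)CO | starting material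
8 | (5R)-5-{[(tert-butyldimethylsilyl)oxy]methyl}furan-2(5H)-one | O=C1O[C@H](C=C1)CO[Si](C)(C)C(C)(C)C | intermediate
9 | dilithio derivative of 6 (lithium C10 alkoxide, 2-lithiated dithiane) | C[C@H](O[Si](CC)(CC)CC)[C@@](C)(CC1([Li])SCCCS1)O[Li] | intermediate
10 | lithium enolate of the 4,5-trans conjugate adduct of 9 and 8 | C[C@H](O[Si](CC)(CC)CC)[C@@](C)(CC1(SCCCS1)[C@@H]2C=C(O[Li])O[C@H]2CO[Si](C)(C)C(C)(C)C)O[Li] | intermediate
11 | (3S,4R,5R)-5-{[(tert-butyldimethylsilyl)oxy]methyl}-3-[(dimethylamino)methyl]-4-{2-[(2R,3S)-2-hydroxy-2-methyl-3-(triethylsilyloxy)butyl]-1,3-dithian-2-yl}oxolan-2-one | C[C@H](O[Si](CC)(CC)CC)[C@@](C)(CC1(SCCCS1)[C@@H]2[C@@H](CN(C)C)C(=O)O[C@H]2CO[Si](C)(C)C(C)(C)C)O | intermediate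
12 | (3S,4R,5R)-5-{[(tert-butyldimethylsilyl)oxy]methyl}-3-[(dimethylamino)methyl]-4-[(3R,4S)-3-hydroxy-3-methyl-4-(triethylsilyloxy)pentanoyl]oxolan-2-one | C[C@H](O[Si](CC)(CC)CC)[C@@](C)(CC(=O)[C@@H]2[C@@H](CN(C)C)C(=O)O[C@H]2CO[Si](C)(C)C(C)(C)C)O | intermediate
13 | (3S,4S,5R)-5-{[(tert-butyldimethylsilyl)oxy]methyl}-3-[(dimethylamino)methyl]-4-[(1R,3R,4S)-1,3-dihydroxy-3-methyl-4-(triethylsilyloxy)pentyl]oxolan-2-one | C[C@H](O[Si](CC)(CC)CC)[C@@](C)(C[C@@H](O)[C@@H]2[C@@H](CN(C)C)C(=O)O[C@H]2CO[Si](C)(C)C(C)(C)C)O | intermediate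
14 | benzyl (diethoxyphosphoryl)acetate | CCOP(=O)(OCC)CC(=O)OCc1ccccc1 | starting material
15 | (chloromethoxy)tri(propan-2-yl)silane (TOM-Cl) | ClCO[Si](C(C)C)(C(C)C)C(C)C | starting material
16 | benzyl 2-(diethoxyphosphoryl)-3-[(triisopropylsilyl)oxy]propanoate (racemic) | CCOP(=O)(OCC)C(CO[Si](C(C)C)(C(C)C)C(C)C)C(=O)OCc1ccccc1 | intermediate
17 | 2-(diethoxyphosphoryl)-3-[(triisopropylsilyl)oxy]propanoic acid (racemic) | CCOP(=O)(OCC)C(CO[Si](C(C)C)(C(C)C)C(C)C)C(=O)O | intermediate
18 | (1R,3R,4S)-1-[(2R,3S,4S)-2-{[(tert-butyldimethylsilyl)oxy]methyl}-4-[(dimethylamino)methyl]-5-oxooxolan-3-yl]-3-hydroxy-3-methyl-4-[(triethylsilyl)oxy]pentyl 2-(diethoxyphosphoryl)-3-[(triisopropylsilyl)oxy]propanoate (both epimers at the phosphonate carbon) | C[C@H](O[Si](CC)(CC)CC)[C@@](C)(C[C@@H](OC(=O)C(CO[Si](C(C)C)(C(C)C)C(C)C)P(=O)(OCC)OCC)[C@@H]2[C@@H](CN(C)C)C(=O)O[C@H]2CO[Si](C)(C)C(C)(C)C)O | intermediate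
19 | (1R,3R,4S)-1-[(2R,3S,4S)-4-[(dimethylamino)methyl]-2-(hydroxymethyl)-5-oxooxolan-3-yl]-3,4-dihydroxy-3-methylpentyl 2-(diethoxyphosphoryl)-3-[(triisopropylsilyl)oxy]propanoate | C[C@H](O)[C@@](C)(C[C@@H](OC(=O)C(CO[Si](C(C)C)(C(C)C)C(C)C)P(=O)(OCC)OCC)[C@@H]2[C@@H](CN(C)C)C(=O)O[C@H]2CO)O | intermediate
20 | (1R,3R)-1-[(2R,3S,4S)-4-[(dimethylamino)methyl]-2-formyl-5-oxooxolan-3-yl]-3-hydroxy-3-methyl-4-oxopentyl 2-(diethoxyphosphoryl)-3-[(triisopropylsilyl)oxy]propanoate | CC(=O)[C@@](C)(C[C@@H](OC(=O)C(CO[Si](C(C)C)(C(C)C)C(C)C)P(=O)(OCC)OCC)[C@@H]2[C@@H](CN(C)C)C(=O)O[C@H]2C=O)O | intermediate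
21 | (3S,3aS,4R,8aS)-3-[(dimethylamino)methyl]-4-[(2R)-2-hydroxy-2-methyl-3-oxobutyl]-7-{[(triisopropylsilyl)oxy]methyl}-3,3a,4,8a-tetrahydro-2H-furo[3,2-c]oxepine-2,6-dione | CC(=O)[C@@](C)(C[C@@H](OC(=O)C(CO[Si](C(C)C)(C(C)C)C(C)C)=C[C@@H]2OC(=O)[C@@H]1CN(C)C)[C@H]12)O | intermediate
22 | ring-expanded hydroxy β-diketone (ten-membered carbocycle with C1 and C3 ketones, free C8–OH and C10–OH, 4Z; diketo tautomer shown) | CN(C)C[C@H]1C(=O)O[C@H]2/C=C(/CO[Si](C(C)C)(C(C)C)C(C)C)C(=O)CC(=O)[C@@](C)(C[C@@H](O)[C@H]12)O | intermediate
23 | bridged hemiketal (C10–O–C3(OH) tetrahydrofuran-3-one, either C3 epimer) | CN(C)C[C@H]1C(=O)O[C@H]2/C=C(/CO[Si](C(C)C)(C(C)C)C(C)C)C3(O)CC(=O)[C@@](C)(C[C@@H](O)[C@H]12)O3 | intermediate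
24 | (4Z,6S,7S,8R,10R,11S)-8-hydroxy furanone: target skeleton with free C8–OH, C15–OTIPS and C11–CH2NMe2 | CN(C)C[C@H]1C(=O)O[C@H]2/C=C(/CO[Si](C(C)C)(C(C)C)C(C)C)C3=CC(=O)[C@@](C)(C[C@@H](O)[C@H]12)O3 | intermediate
25 | 8-O-[(E)-but-2-enoyl] derivative of 24 | CN(C)C[C@H]1C(=O)O[C@H]2/C=C(/CO[Si](C(C)C)(C(C)C)C(C)C)C3=CC(=O)[C@@](C)(C[C@@H](OC(=O)/C=C/C)[C@H]12)O3 | intermediate
26 | trimethylammonium iodide of 25 | C[N+](C)(C)C[C@H]1C(=O)O[C@H]2/C=C(/CO[Si](C(C)C)(C(C)C)C(C)C)C3=CC(=O)[C@@](C)(C[C@@H](OC(=O)/C=C/C)[C@H]12)O3.[I-] | intermediate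
27 | 15-O-triisopropylsilyl ether of the target | C=C1C(=O)O[C@H]2/C=C(/CO[Si](C(C)C)(C(C)C)C(C)C)C3=CC(=O)[C@@](C)(C[C@@H](OC(=O)/C=C/C)[C@H]12)O3 | intermediate
28 | CNP0225232.1 | C=C1C(=O)O[C@H]2/C=C(/CO)C3=CC(=O)[C@@](C)(C[C@@H](OC(=O)/C=C/C)[C@H]12)O3 | target

## Step count and risks

Total step count: 17. Longest linear sequence: 14 steps (1, 2, 3, 5, 6, 7, 10, 11, 12, 13, 14, 15, 16, 17, from 1); step 4 and steps 8–9 are side branches.

Least certain steps:

Step 14 (key step, carries the label). The enolate may fail to engage the lactone carbonyl, or the freed C8 alkoxide may translactonise the γ-lactone before it is protonated. During work-up the hydroxy β-diketone may revert by retro-Claisen (O8 recapturing C3), and dehydration may run through O8 instead of O10. Fallback with known chemistry only, setting out from 13 and coming back at 25: C3 is placed on the tertiary O10 instead of O8, so that the C–C bond forms by the textbook five-membered O→C acyl shift of an α-acyloxy ketone and the medium ring is closed beforehand as a lactone. 13 is acylated at the secondary C8–OH with (E)-crotonic anhydride/DMAP to give the C8 crotonate F1. HF·pyridine removes the TBS and TES groups to give the triol F2, and Dess–Martin oxidation gives the keto aldehyde F3. Yamaguchi esterification (2,4,6-trichlorobenzoyl chloride, Et3N, DMAP) of the tertiary α-ketol hydroxyl with 17 gives the C10 phosphonoacetate F4. Masamune–Roush Horner–Wadsworth–Emmons closure at high dilution gives the nine-membered (Z)-enoate lactone F5. LiHMDS (1.05 equiv, −78 °C) followed by aqueous HCl then performs the established acyl shift and cyclodehydration and gives 25 directly. The price is a nine-membered ring closure by olefination and an enolate step next to the crotonate.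

Step 5. The hindered dithiane may be metalated incompletely beside the alkoxide, the basic anion may remove the γ-proton of 8 instead of adding, and the Mannich trap may be inefficient. Fallback, setting out from 6 and coming back at 12: the dianion is replaced by a protected mono-anion. 6 is silylated (TMSCl, imidazole) to the tertiary trimethylsilyl ether F6. Its lithio derivative (n-BuLi, THF–HMPA) is added to 8 and trapped with Eschenmoser's salt to give the O-silylated Mannich lactone F7. The mercury(II) hydrolysis of step 6 with a dilute aqueous AcOH wash then removes both the dithiane and the labile tertiary TMS ether and gives 12.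

Step 7. Facial selectivity may be poor, because the 1,3-induction comes from a tertiary carbinol whose two carbon substituents differ only moderately in size and it must override the Felkin bias of C7. Fallback, setting out from 12 and coming back at 18: the Felkin preference is used instead of fought. L-Selectride (THF, −78 °C) gives the 8-epi diol F8, and Mitsunobu esterification with 17 (PPh3, DIAD) inverts C8 while forming the C8–O ester, so that 18 is reached without the separate step 10.

Step 13. The phosphonate anion may add to the C1 ketone, C6 next to the aldehyde may epimerise, the silyloxy group may β-eliminate, or oligomers may form. Fallback, setting out from 19 and coming back at 21: the competing ketone is removed from the ring-closing substrate. TEMPO/PhI(OAc)2 oxidises only the primary alcohol to give the hydroxy aldehyde F9, the same olefination closes the ring to the carbinol lactone F10, and Dess–Martin oxidation of the remaining secondary alcohol gives 21.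

## Further compounds

F1 | step 14 | C8 (E)-but-2-enoate of 13 | C[C@H](O[Si](CC)(CC)CC)[C@@](C)(C[C@@H](OC(=O)/C=C/C)[C@@H]2[C@@H](CN(C)C)C(=O)O[C@H]2CO[Si](C)(C)C(C)(C)C)O
F2 | step 14 | triol from F1 (C1–OH, C5–OH, C10–OH free, C8 crotonate) | C[C@H](O)[C@@](C)(C[C@@H](OC(=O)/C=C/C)[C@@H]2[C@@H](CN(C)C)C(=O)O[C@H]2CO)O
F3 | step 14 | keto aldehyde from F2 (C1 methyl ketone, C5 aldehyde, C8 crotonate) | CC(=O)[C@@](C)(C[C@@H](OC(=O)/C=C/C)[C@@H]2[C@@H](CN(C)C)C(=O)O[C@H]2C=O)O
F4 | step 14 | C10 ester of F3 with 17 (tertiary phosphonoacetate) | CC(=O)[C@@](C)(C[C@@H](OC(=O)/C=C/C)[C@@H]2[C@@H](CN(C)C)C(=O)O[C@H]2C=O)OC(=O)C(CO[Si](C(C)C)(C(C)C)C(C)C)P(=O)(OCC)OCC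
F5 | step 14 | nine-membered (Z)-enoate lactone (O10–C3 ester) with C10 acetyl and C8 crotonate | CN(C)C[C@H]1C(=O)O[C@H]2/C=C(/CO[Si](C(C)C)(C(C)C)C(C)C)C(=O)O[C@](C)(C[C@@H](OC(=O)/C=C/C)[C@H]12)C(C)=O
F6 | step 5 | tertiary trimethylsilyl ether of 6 | C[C@H](O[Si](CC)(CC)CC)[C@@](C)(CC1SCCCS1)O[Si](C)(C)C
F7 | step 5 | C10-O-trimethylsilyl ether of 11 | C[C@H](O[Si](CC)(CC)CC)[C@@](C)(CC1(SCCCS1)[C@@H]2[C@@H](CN(C)C)C(=O)O[C@H]2CO[Si](C)(C)C(C)(C)C)O[Si](C)(C)C
F8 | step 7 | C8 epimer of 13 (8S carbinol) | C[C@H](O[Si](CC)(CC)CC)[C@@](C)(C[C@H](O)[C@@H]2[C@@H](CN(C)C)C(=O)O[C@H]2CO[Si](C)(C)C(C)(C)C)O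
F9 | step 13 | hydroxy aldehyde from 19 (C5 aldehyde, C1 carbinol retained) | C[C@H](O)[C@@](C)(C[C@@H](OC(=O)C(CO[Si](C(C)C)(C(C)C)C(C)C)P(=O)(OCC)OCC)[C@@H]2[C@@H](CN(C)C)C(=O)O[C@H]2C=O)O
F10 | step 13 | seven-membered enoate lactone with C1 carbinol (1-dihydro-21) | C[C@H](O)[C@@](C)(C[C@@H](OC(=O)C(CO[Si](C(C)C)(C(C)C)C(C)C)=C[C@@H]2OC(=O)[C@@H]1CN(C)C)[C@H]12)O
A1 | alternative 1 | methyl (2Z,4R)-2-(bromomethyl)-4-[(triethylsilyl)oxy]-5-[(2R)-2-methyl-3-oxo-5-{(Z)-3-oxo-1-[(triisopropylsilyloxy)methyl]prop-1-en-1-yl}-2,3-dihydrofuran-2-yl]pent-2-enoate | COC(=O)/C(CBr)=C/[C@H](O[Si](CC)(CC)CC)C[C@@]1(C)OC(=CC1=O)/C(CO[Si](C(C)C)(C(C)C)C(C)C)=C\C=O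
A2 | alternative 2 | 1-[5-(benzyloxy)-3-{[(triisopropylsilyl)oxy]methyl}-6-vinyl-5,6-dihydro-2H-pyran-2-yl]-3-diazobutan-2-one (2,6-trans; C5 configured as C6 of the target) | CC(=[N+]=[N-])C(=O)C[C@H]1O[C@H](C=C)[C@@H](OCc2ccccc2)C=C1CO[Si](C(C)C)(C(C)C)C(C)C
A3 | alternative 3 | tricyclic dienol ether: (2R)-2-acetyl-2-methyl-2,3-dihydrofuran fused through its C3=C8 enol-ether bond to a cyclohexadiene bearing the trans-fused γ-lactone and the CH2OTIPS group | CC(=O)[C@@]1(C)CC2=C(O1)C(CO[Si](C(C)C)(C(C)C)C(C)C)=C[C@@H]3OC(=O)C[C@@H]23
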